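## Structural features

The target is a flavanone: benzene ring A (C4a, C5, C6, C7, C8, C8a) is fused through the C4a–C8a bond to the dihydropyran-4-one ring C (O1, C2, C3, C4), and the 4-hydroxyphenyl ring B is attached to C2. Ring A carries no hydrogen: C5 bears a hydroxyl hydrogen-bonded to the C4 carbonyl, C6 and C8 bear prenyl (3-methylbut-2-enyl) groups, and C7 between them bears the methoxy group. C2, of S configuration, is the only stereocentre, so no neighbouring centre can relay configuration and it must be set by an external chiral influence. C2 is also configurationally fragile: it is benzylic, bound to O1 and β to the C4 carbonyl, so base opens ring C to the 2'-hydroxychalcone (through the C3 enolate or, once O4' is free, through a para-quinone methide) and re-closure racemises. The prenyl groups do not tolerate strong acid (cyclisation onto the flanking oxygens), halogenating or epoxidising reagents, or hydrogenation. The real difficulty is therefore to combine a crowded, regiodefined hexasubstituted ring A with a single labile stereocentre that must be created and then carried under near-neutral conditions. The key step exploits the C2–H bond, which is benzylic, α to O1 and six atoms from C3 along C3–C4–C4a–C8a–O1–C2, so a carbenoid at C3 can reach it. The fifth atom from C3 is an oxygen on either side (O1, O5), and the prenyl groups on C6 and C8 are meta to C4a and out of reach.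

## Logic of the disconnections

**14 to 13.** The O5–H and O4'–H bonds are traced back to O–Si bonds. A free O5–H would quench a carbenoid by O–H insertion, and a free O4'–H would interfere with the etherification, so both are masked by the same silyl group. The gain is one final operation that unmasks both phenols. The demand is desilylation under buffered, non-basic conditions so that ring C does not open.

**13 to 12.** The C2–C3 bond is cut, which opens ring C and removes the only stereocentre. C3 becomes a diazo carbon next to the C4 carbonyl and C2 becomes the methylene of a benzylic ether on O1. The gain is an achiral precursor made from an acetophenone and a benzylic alcohol. The demand is that a chiral catalyst selects one of two enantiotopic hydrogens, and that the carbenoid prefers this C–H bond over the lone pairs of O1 and O5. O5 therefore carries a group with no C–H bond on the atom bound to oxygen.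

**12 to 9 (through 11 and 10).** The C3=N bond is removed and C3 reverts to the methyl group of an aryl methyl ketone. Diazo transfer to an activated methyl ketone avoids diazomethane and the acid chloride of a di-ortho-substituted benzoic acid. The gain is that the whole skeleton is now a plain acetophenone. The demand is enolisation and C-acylation beside a crowded ring without migration of the neighbouring silyl group.

**9 to 8.** The O5–Si bond is cut. The silyl group is needed only from the diazo transfer onwards, and removing it reveals the phenol that made the preceding etherification selective. The demand is silylation of a chelated phenol flanked by two ortho substituents.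

**8 to 5 and 7.** The O1–CH2 bond is cut, which separates ring B and the future C2 from ring A. Because 5 is symmetric, either phenol gives 8, so no regiochemical question arises. The gain is convergence on two fragments. The demand is that etherification stops after one phenol.

**7 to 6.** The O4'–Si bond is cut. The same silyl group is used as on O5 so that one reagent removes both. The demand is silylation of the phenol and not the benzylic alcohol.

**5 to 4.** The O7–CH3 bond is cut. The gain is a precursor with three free hydroxyls whose ring carbons are strongly nucleophilic. The demand is methylation of the one hydroxyl outside the carbonyl chelate.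

**4 to 1 and 2 (through 3).** The C6–CH2 and C8–CH2 bonds are cut at the two nucleophilic ring carbons of a phloroglucinol anion. The gain is the largest in the plan: ring A with its acetyl group and all three oxygens is bought intact. The demand is C- and not O-alkylation, and stopping after two alkylations.

## Other disconnections considered

**Alternative 1:** The cut is at the aryl–CH2 bonds of both prenyl groups (C6–CH2 and C8–CH2), each traced back to an O-bound 2-methylbut-3-en-2-yl group on the neighbouring phenolic oxygen.
- Forward key step: the bis-ether A2 is heated. Each ether undergoes an aromatic Claisen rearrangement (a [3,3] shift with allylic transposition) to the only free ortho carbon and the dienone tautomerises, giving A1 without closing a ring.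
- In its favour: the regiochemistry is fixed by the position of the oxygens, the tertiary ether inverts to a primary prenyl group, nothing can be over-alkylated and no reagent is needed. On regiocontrol of prenyl delivery it is better than the chosen plan, whose step 1 relies on the ambident reactivity of a phloroglucinol anion.
- Against it here: A2 must be made by etherifying two carbonyl-chelated phenols with a tertiary propargylic electrophile and then semihydrogenating. The freed ortho-prenyl phenols can add to their own alkenes at the rearrangement temperature. The step builds neither ring C nor C2.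
- Comparison: A1 is the same compound as 5, so the alternative competes with steps 1 and 2, not with the carbenoid insertion. Structurally it addresses ring A only. Mechanistically it replaces an ionic C-alkylation by a concerted pericyclic shift. In step economy it is about two steps longer. It is therefore held in reserve as the fallback for step 1.

**Alternative 2:** The cut is at C5–C6 and C7–C8 (and, within the cascade, C4a–C5), so ring A is assembled from a four-carbon cyclobutenone and a two-carbon alkyne.
- Forward key step: cyclobutenone A3 and ynol ether A4 are heated. Four-electron ring opening of A3 to a vinylketene, regioselective [2+2] cycloaddition with A4, a second four-electron opening to a dienylketene, six-electron ring closure and tautomerisation would give phenol A5 (Danheiser benzannulation).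
- In its favour: one thermal operation places five of the six substituents of ring A with full regiocontrol. The methoxy group ends up flanked by both prenyl groups without any electrophilic prenylation. The two oxygens that become O5 and O1 emerge already differentiated. On convergence and on this differentiation it is better than the chosen plan, which uses chelation to tell two equivalent phenols apart.
- Against it here: A5 lacks the C4 acyl carbon, and acylation at C4a by Friedel–Crafts or Fries chemistry needs Lewis acids that endanger prenyl groups ortho to oxygen. The ethyl ether must later be cleaved beside the C7 methyl ether, again with boron or aluminium halides. A3 and A4 each need several steps of ketene or metalated alkoxyacetylene chemistry. C2 is not addressed.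
- Comparison: structurally it constructs an aromatic ring that the chosen plan buys in 1. Mechanistically it is a metal-free pericyclic cascade and equal to the chosen key step in being a known reaction class. In step economy it is clearly longer (about five steps to A5, then acylation, dealkylation and an enantioselective closure of ring C).

**Alternative 3:** The cut is at C8–C8a and C4a–C5, so ring A is annulated onto a ring C that already carries the C2 stereocentre.
- Forward key step: the ketene acetal diene A6 undergoes a Diels–Alder reaction with the sulfinyl-activated dihydropyranone A7. Its nucleophilic terminus (the future C8) bonds to the β-carbon of the enone (the future C8a). Syn-elimination of benzenesulfenic acid and loss of methoxytrimethylsilane would then aromatise ring A to A8 with the C5 hydroxyl free.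
- In its favour: C2 would come from a catalytic asymmetric hetero-Diels–Alder reaction of an aryl aldehyde with a 1-methoxy-3-silyloxybutadiene, whose sense of induction is more predictable than that of a carbenoid insertion. On this point the alternative is better. O5 emerges unprotected and distinct from O1, the plan is convergent, and the final deprotection is a single silyl cleavage, equal to the chosen plan.
- Against it here: A6 is a tetrasubstituted diene with a substituent on its reacting terminus and must reach the s-cis form with defined geometry. It meets a β-oxygenated, weakly electrophilic dienophile at a carbon that becomes fully substituted, so two crowded bonds form at once. A6 is hydrolytically labile and needs about three steps from a prenylated β-ketoester. A7 and A8 can lose configuration by retro-oxa-Michael opening under heat or Lewis acid.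
- Comparison: structurally both plans set C2 by catalysis, the alternative earlier. Mechanistically a bimolecular cycloaddition–elimination cascade replaces an intramolecular insertion. The step count is comparable (about nine), but the pivotal cycloaddition is less well precedented for such substituted partners than the insertion is for its substrate class.

Key step: step 7

Assumption: the sense in which the catalyst selects between the enantiotopic benzylic hydrogens cannot be derived with certainty for this substrate; the enantiomer of Rh2(PTTL)4 used is the one that proves to select the pro-S hydrogen.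

## Route

Step 1
Reactants: 1 2,4,6-trihydroxyacetophenone; 2 prenyl bromide (1-bromo-3-methylbut-2-ene)
Product: 4 1-[2,4,6-trihydroxy-3,5-bis(3-methylbut-2-enyl)phenyl]ethanone, via 3-prenyl-2,4,6-trihydroxyacetophenone 3 (not isolated)
Conditions: 2 (2.1 equiv), 10% aq KOH, 0 °C to rt
Reagents that add atoms: none
Why: Phenoxide C-alkylation of an acylphloroglucinol: in aqueous hydroxide the hydrogen-bonded polyanion attacks the soft allylic bromide through its two free ring carbons (first to 3, then to 4) in preference to oxygen, the classical bis-prenylation by which deoxyhumulone-type acylphloroglucinols are made; about two equivalents of 2 at 0 °C should hold back a third, dearomatising alkylation.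

Step 2
Reactants: 4 1-[2,4,6-trihydroxy-3,5-bis(3-methylbut-2-enyl)phenyl]ethanone
Product: 5 1-[2,6-dihydroxy-4-methoxy-3,5-bis(3-methylbut-2-enyl)phenyl]ethanone
Conditions: MeI (1.05 equiv), K2CO3 (1.0 equiv), acetone, 0 °C to rt
Reagents that add atoms: iodomethane, CI
Why: Williamson O-methylation with one equivalent of base: the 4-OH, para to the acetyl group and outside the carbonyl chelate, is the most acidic and least hydrogen-bonded hydroxyl, so it should be ionised and methylated in preference to the two ortho hydroxyls.

Step 3
Reactants: 6 4-hydroxybenzyl alcohol
Product: 7 [4-(triisopropylsilyloxy)phenyl]methanol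
Conditions: NaH (1.0 equiv), THF, 0 °C; TIPSCl (1.0 equiv), 0 °C to rt
Reagents that add atoms: chlorotriisopropylsilane, CC(C)[Si](Cl)(C(C)C)C(C)C
Why: Chemoselective silylation through the phenoxide: one equivalent of hydride removes only the phenolic proton (about five pKa units more acidic than the alcohol), and the phenoxide captures the bulky silyl chloride, which reacts only slowly with a neutral primary alcohol when no nucleophilic catalyst is present.

Step 4
Reactants: 5 1-[2,6-dihydroxy-4-methoxy-3,5-bis(3-methylbut-2-enyl)phenyl]ethanone; 7 [4-(triisopropylsilyloxy)phenyl]methanol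
Product: 8 1-[2-hydroxy-4-methoxy-3,5-bis(3-methylbut-2-enyl)-6-(4-triisopropylsilyloxybenzyloxy)phenyl]ethanone
Conditions: 7 (1.05 equiv), PPh3, DIAD, THF, 0 °C to rt
Reagents that add atoms: none
Why: Mitsunobu etherification: the acidic phenol of 5 protonates the betaine and its phenoxide displaces the oxyphosphonium of the primary benzylic alcohol; the two phenols of 5 are equivalent by symmetry, and after the first etherification the remaining hydroxyl is locked in a strong hydrogen bond to the carbonyl group, so the reaction should stop at the mono-ether. No lachrymatory, labile benzylic halide has to be made.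

Step 5
Reactants: 8 1-[2-hydroxy-4-methoxy-3,5-bis(3-methylbut-2-enyl)-6-(4-triisopropylsilyloxybenzyloxy)phenyl]ethanone
Product: 9 1-[4-methoxy-3,5-bis(3-methylbut-2-enyl)-2-(4-triisopropylsilyloxybenzyloxy)-6-(triisopropylsilyloxy)phenyl]ethanone
Conditions: TIPSOTf (1.3 equiv), 2,6-lutidine (2.5 equiv), CH2Cl2, 0 °C to rt
Reagents that add atoms: triisopropylsilyl trifluoromethanesulfonate, CC(C)[Si](OS(=O)(=O)C(F)(F)F)(C(C)C)C(C)C
Why: Silylation of a hindered, chelated phenol with a silyl triflate and a non-nucleophilic pyridine base; the triflate is reactive enough to break the O–H···O=C chelate, while 2,6-lutidine is too weak a base to enolise the twisted aryl methyl ketone competitively and keeps the medium free of acid for the prenyl groups and the benzylic ether.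

Step 6
Reactants: 9 1-[4-methoxy-3,5-bis(3-methylbut-2-enyl)-2-(4-triisopropylsilyloxybenzyloxy)-6-(triisopropylsilyloxy)phenyl]ethanone
Product: 12 2-diazo-1-[4-methoxy-3,5-bis(3-methylbut-2-enyl)-2-(4-triisopropylsilyloxybenzyloxy)-6-(triisopropylsilyloxy)phenyl]ethanone, via trifluoroacetyl diketone 10 (not isolated), via diazo trifluoroacetyl diketone 11 (not isolated)
Conditions: LiHMDS, THF, −78 °C; CF3CO2CH2CF3, −78 °C; then p-ABSA, Et3N, H2O, MeCN, rt
Reagents that add atoms: 4-acetamidobenzenesulfonyl azide, CC(=O)Nc1ccc(cc1)S(=O)(=O)N=[N+]=[N-]; 2,2,2-trifluoroethyl trifluoroacetate, O=C(OCC(F)(F)F)C(F)(F)F (its atoms are kept in 10 and 11 only)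
Why: Detrifluoroacetylative diazo transfer: the kinetic lithium enolate of the methyl ketone is C-acylated to diketone 10, the sulfonyl azide transfers N2 to its activated methylene (Regitz-type diazo transfer) to give 11, and water with triethylamine cleaves the trifluoroacetyl group by retro-Claisen fragmentation to leave the terminal diazoketone 12; diazomethane, an acid chloride and the more hazardous low-molecular-weight sulfonyl azides are all avoided.

Step 7
Reactants: 12 2-diazo-1-[4-methoxy-3,5-bis(3-methylbut-2-enyl)-2-(4-triisopropylsilyloxybenzyloxy)-6-(triisopropylsilyloxy)phenyl]ethanone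
Product: 13 (2S)-7-methoxy-6,8-bis(3-methylbut-2-enyl)-5-(triisopropylsilyloxy)-2-[4-(triisopropylsilyloxy)phenyl]chroman-4-one
Conditions: enantiopure Rh2(PTTL)4 (2 mol %, the form found to give (2S)-13), CH2Cl2 (0.01 M), 0 °C, 12 added over 6 h
Reagents that add atoms: none
Why: Dirhodium tetrakis(N-phthaloyl-tert-leucinate), Rh2(PTTL)4 (divalent rhodium), is attacked by the diazo carbon, nitrogen is lost and an electrophilic rhodium carbenoid is formed at C3. The carbenoid inserts into a benzylic C–H bond of the O1–CH2–aryl group through a concerted, asynchronous three-centre transition state with hydride-transfer character, forming C2–C3 with retention at C2 and releasing the catalyst. The closest known reaction type is the enantioselective intramolecular C–H insertion of 2-alkoxyaryl diazoketones next to the ether oxygen, which gives 2-substituted chroman-4-ones under chiral dirhodium carboxylates. Ring C closes as a six-membered ring by 1,6-insertion; a five-membered alternative does not exist because the fifth atom from C3 is an oxygen on both sides. C2 is set under catalyst control: the chiral pocket of the four phthalimido-tert-leucinate ligands distinguishes the two enantiotopic benzylic hydrogens, and replacement of the pro-S hydrogen gives the (2S) product. The step needs chemoselectivity for C–H insertion over oxonium ylide formation at O1 (followed by 1,2-shift of the benzyl group) and at O5: the targeted C–H bond is doubly activated by the α-oxygen and the electron-rich aryl group, the O1 lone pairs are delocalised into the acylated ring and flanked by the C8 prenyl group, and O5 carries a bulky, weakly donating silyl group with no C–H bond on the atom bound to oxygen. The prenyl groups sit on C6 and C8, meta to C4a, so neither their alkenes nor their allylic C–H bonds can reach C3 within the molecule, and slow addition at high dilution should suppress intermolecular cyclopropanation and carbene dimerisation. The low temperature and the carboxylate catalyst disfavour Wolff rearrangement.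

Step 8
Reactants: 13 (2S)-7-methoxy-6,8-bis(3-methylbut-2-enyl)-5-(triisopropylsilyloxy)-2-[4-(triisopropylsilyloxy)phenyl]chroman-4-one
Product: 14 (2S)-5-hydroxy-2-(4-hydroxyphenyl)-7-methoxy-6,8-bis(3-methylbut-2-enyl)chroman-4-one
Conditions: Bu4NF (3 equiv), AcOH (3.3 equiv), THF, 0 °C to rt
Reagents that add atoms: none
Why: Fluoride-mediated cleavage of both aryl silyl ethers through pentacoordinate silicon; acetic acid keeps the liberated phenols protonated, so neither the C3 enolate nor the 4'-phenoxide and quinone methide pathway that would open ring C and racemise C2 is populated, and the prenyl groups meet no strong acid.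

## Compound list

1 | 2,4,6-trihydroxyacetophenone | CC(=O)c1c(O)cc(O)cc1O | starting material
2 | prenyl bromide (1-bromo-3-methylbut-2-ene) | CC(C)=CCBr | starting material
3 | 1-[2,4,6-trihydroxy-3-(3-methylbut-2-enyl)phenyl]ethanone (not isolated) | CC(=O)c1c(O)cc(O)c(CC=C(C)C)c1O | intermediate
4 | 1-[2,4,6-trihydroxy-3,5-bis(3-methylbut-2-enyl)phenyl]ethanone | CC(=O)c1c(O)c(CC=C(C)C)c(O)c(CC=C(C)C)c1O | intermediate
5 | 1-[2,6-dihydroxy-4-methoxy-3,5-bis(3-methylbut-2-enyl)phenyl]ethanone | CC(=O)c1c(O)c(CC=C(C)C)c(OC)c(CC=C(C)C)c1O | intermediate
6 | 4-hydroxybenzyl alcohol | OCc1ccc(O)cc1 | starting material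
7 | [4-(triisopropylsilyloxy)phenyl]methanol | OCc1ccc(O[Si](C(C)C)(C(C)C)C(C)C)cc1 | intermediate
8 | 1-[2-hydroxy-4-methoxy-3,5-bis(3-methylbut-2-enyl)-6-(4-triisopropylsilyloxybenzyloxy)phenyl]ethanone | COc1c(CC=C(C)C)c(O)c(C(C)=O)c(OCc2ccc(O[Si](C(C)C)(C(C)C)C(C)C)cc2)c1CC=C(C)C | intermediate
9 | 1-[4-methoxy-3,5-bis(3-methylbut-2-enyl)-2-(4-triisopropylsilyloxybenzyloxy)-6-(triisopropylsilyloxy)phenyl]ethanone | COc1c(CC=C(C)C)c(O[Si](C(C)C)(C(C)C)C(C)C)c(C(C)=O)c(OCc2ccc(O[Si](C(C)C)(C(C)C)C(C)C)cc2)c1CC=C(C)C | intermediate
10 | 4,4,4-trifluoro-1-[4-methoxy-3,5-bis(3-methylbut-2-enyl)-2-(4-triisopropylsilyloxybenzyloxy)-6-(triisopropylsilyloxy)phenyl]butane-1,3-dione (not isolated) | COc1c(CC=C(C)C)c(O[Si](C(C)C)(C(C)C)C(C)C)c(C(=O)CC(=O)C(F)(F)F)c(OCc2ccc(O[Si](C(C)C)(C(C)C)C(C)C)cc2)c1CC=C(C)C | intermediate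
11 | 2-diazo-4,4,4-trifluoro-1-[4-methoxy-3,5-bis(3-methylbut-2-enyl)-2-(4-triisopropylsilyloxybenzyloxy)-6-(triisopropylsilyloxy)phenyl]butane-1,3-dione (not isolated) | COc1c(CC=C(C)C)c(O[Si](C(C)C)(C(C)C)C(C)C)c(C(=O)C(=[N+]=[N-])C(=O)C(F)(F)F)c(OCc2ccc(O[Si](C(C)C)(C(C)C)C(C)C)cc2)c1CC=C(C)C | intermediate
12 | 2-diazo-1-[4-methoxy-3,5-bis(3-methylbut-2-enyl)-2-(4-triisopropylsilyloxybenzyloxy)-6-(triisopropylsilyloxy)phenyl]ethanone | COc1c(CC=C(C)C)c(O[Si](C(C)C)(C(C)C)C(C)C)c(C(=O)C=[N+]=[N-])c(OCc2ccc(O[Si](C(C)C)(C(C)C)C(C)C)cc2)c1CC=C(C)C | intermediate
13 | (2S)-7-methoxy-6,8-bis(3-methylbut-2-enyl)-5-(triisopropylsilyloxy)-2-[4-(triisopropylsilyloxy)phenyl]chroman-4-one | COc1c(CC=C(C)C)c(O[Si](C(C)C)(C(C)C)C(C)C)c2c(c1CC=C(C)C)O[C@H](c1ccc(O[Si](C(C)C)(C(C)C)C(C)C)cc1)CC2=O | intermediate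
14 | (2S)-5-hydroxy-2-(4-hydroxyphenyl)-7-methoxy-6,8-bis(3-methylbut-2-enyl)chroman-4-one (CNP0121058.1) | COc1c(CC=C(C)C)c(O)c2c(c1CC=C(C)C)O[C@H](c1ccc(O)cc1)CC2=O | target

## Step count and least certain steps

Total step count: 8. Longest linear sequence: 7 steps (steps 1, 2, 4, 5, 6, 7 and 8 from compound 1); step 3 prepares the side-chain alcohol.

**Step 7 (key step).** The most likely failure is loss of chemoselectivity: the carbenoid is captured by a lone pair of O1 before it reaches the C–H bond, and the cyclic oxonium ylide then undergoes 1,2-shift of the electron-rich benzyl group. A second weakness is incomplete discrimination of the enantiotopic hydrogens, because an acceptor-only carbenoid from a terminal diazoketone reacts through an early transition state. The fallback uses a different bond construction, sets out from 5 and returns at 14.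
- Condensation of 5 with N,N-dimethylformamide dimethyl acetal (toluene, 90 °C) would give the enaminone (E)-3-(dimethylamino)-1-[2,6-dihydroxy-4-methoxy-3,5-bis(3-methylbut-2-enyl)phenyl]prop-2-en-1-one F1.
- F1 closes with loss of dimethylamine in warm acetic acid to 5-hydroxy-7-methoxy-6,8-bis(3-methylbut-2-enyl)chromen-4-one F2.
- Silylation as in step 5 gives 7-methoxy-6,8-bis(3-methylbut-2-enyl)-5-(triisopropylsilyloxy)chromen-4-one F3.
- Rhodium-catalysed asymmetric 1,4-addition of commercial 4-(tert-butyldimethylsilyloxy)phenylboronic acid forms the C2–aryl bond and C2, giving (2S)-2-[4-(tert-butyldimethylsilyloxy)phenyl]-7-methoxy-6,8-bis(3-methylbut-2-enyl)-5-(triisopropylsilyloxy)chroman-4-one F4. Conditions: [Rh(OH)(cod)]2 (monovalent rhodium), an electron-poor chiral biaryl bisphosphine in the enantiomeric form that delivers S, toluene/H2O, rt.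
- Buffered fluoride as in step 8 removes both silyl groups and the fallback rejoins the route at 14.

**Step 1.** The most likely failure is over-alkylation with loss of regiocontrol: after two prenylations the anion is still nucleophilic and a third alkylation at a substituted carbon dearomatises ring A, while part of the material stops at 3 or is alkylated on oxygen. The fallback sets out from 1 and returns at 5, replacing steps 1 and 2.
- 4-O-Methylation of 1 under the conditions of step 2 gives 1-(2,6-dihydroxy-4-methoxyphenyl)ethanone F5.
- Double etherification with 3-chloro-3-methylbut-1-yne (K2CO3, KI, CuI cat., acetone, reflux) gives 1-[4-methoxy-2,6-bis(2-methylbut-3-yn-2-yloxy)phenyl]ethanone F6.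
- Semihydrogenation (H2, Pd on CaCO3 poisoned with Pb(OAc)2, quinoline) gives 1-[4-methoxy-2,6-bis(2-methylbut-3-en-2-yloxy)phenyl]ethanone F7 (the same structure as A2).
- Heating in N,N-diethylaniline at about 140 °C triggers the double aromatic Claisen rearrangement, which delivers both prenyl groups to the only free ortho carbons and gives 5.

**Step 4.** The most likely failure is ionisation of the activated, electron-rich benzylic oxyphosphonium before the hindered phenoxide attacks, which leads to alkylation of the hydrazide by-product or self-condensation; coupling at a phenol flanked by two ortho substituents may also be slow. The fallback sets out from 7 and 5 and returns at 8. Appel bromination of 7 (CBr4, PPh3, CH2Cl2, 0 °C) gives 4-(triisopropylsilyloxy)benzyl bromide F8, which is used at once in a Williamson etherification of 5 (K2CO3, acetone, rt). The same chelation effect should stop that reaction at the mono-ether 8.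

**Step 5.** The most likely failure is sluggish silylation of a chelated phenol flanked by the acetyl and a prenyl group, with competing enol silylation of the ketone or Lewis-acid cleavage of the electron-rich benzylic ether by the silyl triflate. The fallback inverts the order of steps 4 and 5; it sets out from 5 and returns at 9. Mono-silylation of 5 (TIPSOTf, 2,6-lutidine, CH2Cl2, −40 °C) gives 1-[2-hydroxy-4-methoxy-3,5-bis(3-methylbut-2-enyl)-6-(triisopropylsilyloxy)phenyl]ethanone F9; this should be easier because the two hydroxyls of 5 share the chelate and no acid-labile benzylic ether is yet present. Mitsunobu etherification of F9 with 7 (PPh3, DIAD, THF) then gives 9.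

**Step 6.** The most likely failure is incomplete C-acylation of a sterically shielded enolate, or transfer of the O5 silyl group to the enolate oxygen through a six-membered transition state. The fallback uses no strong base; it sets out from 9 and returns at 12. Condensation of 9 with N,N-dimethylformamide dimethyl acetal (neat, 110 °C) gives the enaminone (E)-3-(dimethylamino)-1-[4-methoxy-3,5-bis(3-methylbut-2-enyl)-2-(4-triisopropylsilyloxybenzyloxy)-6-(triisopropylsilyloxy)phenyl]prop-2-en-1-one F10. Diazo transfer from 4-acetamidobenzenesulfonyl azide to F10 (MeCN, rt; cycloaddition to the enamine double bond and fragmentation of the triazoline) gives 12 together with the N-sulfonylformamidine.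

## Further compounds

F1 | step 7 | (E)-3-(dimethylamino)-1-[2,6-dihydroxy-4-methoxy-3,5-bis(3-methylbut-2-enyl)phenyl]prop-2-en-1-one | CN(C)/C=C/C(=O)c1c(O)c(CC=C(C)C)c(OC)c(CC=C(C)C)c1O
F2 | step 7 | 5-hydroxy-7-methoxy-6,8-bis(3-methylbut-2-enyl)chromen-4-one | COc1c(CC=C(C)C)c(O)c2c(c1CC=C(C)C)OC=CC2=O
F3 | step 7 | 7-methoxy-6,8-bis(3-methylbut-2-enyl)-5-(triisopropylsilyloxy)chromen-4-one | COc1c(CC=C(C)C)c(O[Si](C(C)C)(C(C)C)C(C)C)c2c(c1CC=C(C)C)OC=CC2=O
F4 | step 7 | (2S)-2-[4-(tert-butyldimethylsilyloxy)phenyl]-7-methoxy-6,8-bis(3-methylbut-2-enyl)-5-(triisopropylsilyloxy)chroman-4-one | COc1c(CC=C(C)C)c(O[Si](C(C)C)(C(C)C)C(C)C)c2c(c1CC=C(C)C)O[C@H](c1ccc(O[Si](C)(C)C(C)(C)C)cc1)CC2=O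
F5 | step 1 | 1-(2,6-dihydroxy-4-methoxyphenyl)ethanone | CC(=O)c1c(O)cc(OC)cc1O
F6 | step 1 | 1-[4-methoxy-2,6-bis(2-methylbut-3-yn-2-yloxy)phenyl]ethanone | CC(=O)c1c(OC(C)(C)C#C)cc(OC)cc1OC(C)(C)C#C
F7 | step 1 | 1-[4-methoxy-2,6-bis(2-methylbut-3-en-2-yloxy)phenyl]ethanone | CC(=O)c1c(OC(C)(C)C=C)cc(OC)cc1OC(C)(C)C=C
F8 | step 4 | 4-(triisopropylsilyloxy)benzyl bromide | BrCc1ccc(O[Si](C(C)C)(C(C)C)C(C)C)cc1
F9 | step 5 | 1-[2-hydroxy-4-methoxy-3,5-bis(3-methylbut-2-enyl)-6-(triisopropylsilyloxy)phenyl]ethanone | CC(=O)c1c(O)c(CC=C(C)C)c(OC)c(CC=C(C)C)c1O[Si](C(C)C)(C(C)C)C(C)C
F10 | step 6 | (E)-3-(dimethylamino)-1-[4-methoxy-3,5-bis(3-methylbut-2-enyl)-2-(4-triisopropylsilyloxybenzyloxy)-6-(triisopropylsilyloxy)phenyl]prop-2-en-1-one | CN(C)/C=C/C(=O)c1c(O[Si](C(C)C)(C(C)C)C(C)C)c(CC=C(C)C)c(OC)c(CC=C(C)C)c1OCc1ccc(O[Si](C(C)C)(C(C)C)C(C)C)cc1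
A1 | alternative 1 | 1-(2,6-dihydroxy-4-methoxy-3,5-diprenylphenyl)ethanone (identical with 5) | CC(=O)c1c(O)c(CC=C(C)C)c(OC)c(CC=C(C)C)c1O
A2 | alternative 1 | 1-[4-methoxy-2,6-bis(2-methylbut-3-en-2-yloxy)phenyl]ethanone | CC(=O)c1c(OC(C)(C)C=C)cc(OC)cc1OC(C)(C)C=C
A3 | alternative 2 | 3-ethoxy-2-(3-methylbut-2-enyl)cyclobut-2-en-1-one | CCOC1=C(CC=C(C)C)C(=O)C1
A4 | alternative 2 | 1-methoxy-5-methylhex-4-en-1-yne | COC#CCC=C(C)C
A5 | alternative 2 | 5-ethoxy-3-methoxy-2,4-bis(3-methylbut-2-enyl)phenol | CCOc1cc(O)c(CC=C(C)C)c(OC)c1CC=C(C)C
A6 | alternative 3 | [1,3-dimethoxy-7-methyl-2-(3-methylbut-2-enyl)octa-1,3,6-trienyl]oxy-trimethylsilane | COC(O[Si](C)(C)C)=C(CC=C(C)C)C(OC)=CCC=C(C)C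
A7 | alternative 3 | (2S)-2-[4-(tert-butyldimethylsilyloxy)phenyl]-5-(phenylsulfinyl)-2,3-dihydropyran-4-one | O=C1C[C@@H](c2ccc(O[Si](C)(C)C(C)(C)C)cc2)OC=C1S(=O)c1ccccc1
A8 | alternative 3 | (2S)-2-[4-(tert-butyldimethylsilyloxy)phenyl]-5-hydroxy-7-methoxy-6,8-bis(3-methylbut-2-enyl)chroman-4-one | COc1c(CC=C(C)C)c(O)c2c(c1CC=C(C)C)O[C@H](c1ccc(O[Si](C)(C)C(C)(C)C)cc1)CC2=O
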